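## Analysis of the target

The target is an acyclic 8-O-4' neolignan: a chain C7–C8–C9 that carries the 3,4,5-trimethoxyphenyl ring (ring A) on C7, is linked through the oxygen on C8 to C4' of the 4-allyl-2,6-dimethoxyphenyl ring (ring B), and ends in an acetylated primary hydroxyl on C9. The two benzene rings are the only rings and both can be bought complete, so no ring has to be closed and the whole task lies in the three-carbon chain. The chain holds two adjacent stereocentres, the benzylic carbinol C7 and the aryl ether carbon C8, both R, which is the threo (1,2-syn) relationship; with no ring to relay it, this relationship must come from acyclic control. Three groups are sensitive: the terminal allyl group on ring B rules out hydrogenolysis, hydroboration and any base strong enough to move the double bond into conjugation; the primary acetate can migrate to O7 or be cleaved under base; and the C7 alcohol is benzylic to an electron-rich ring and can ionise in acid. The synthesis is hard for two reasons: the C8–O4' bond joins a secondary carbon to a phenol oxygen flanked by two methoxy groups, so a late substitution at C8 would be slow and would compete with elimination, and O7 and O9 must end up differently substituted. The plan rests on the position of C9: it is a single oxygenated carbon on C8, and C8 is alpha to C7. With C7 at the ketone oxidation level, C8 becomes an enol carbon that can take up formaldehyde, and the aryl ether bond can be made earlier, at a primary phenacyl carbon, before any stereocentre exists.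

## Retrosynthetic reasoning

The O9–acetyl bond of target 12, (2R,3R)-2-(4-allyl-2,6-dimethoxyphenoxy)-3-hydroxy-3-(3,4,5-trimethoxyphenyl)propyl acetate, is cut first. This leads back to diol 11, (1R,2R)-2-(4-allyl-2,6-dimethoxyphenoxy)-1-(3,4,5-trimethoxyphenyl)propane-1,3-diol. The acetate is the most base-labile group in the molecule and would migrate or be attacked in any earlier hydride or fluoride step, so it goes on last. The forward reaction has to tell a primary hydroxyl from a secondary benzylic one that is crowded by ring A and by the aryloxy group on C8; that difference in hindrance is large enough for a kinetic acylation.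

Diol 11 is traced back through its O9 tert-butyldimethylsilyl ether 10 to the silyl-protected ketone 9 by cutting the C7–H bond. Taking C7 to the ketone level removes one stereocentre and is what makes C8 enolisable in the later disconnections. In the forward direction a hydride has to add to the C7 carbonyl from the face that the C8 centre dictates. Under the Felkin–Anh model the aryloxy group stands anti to the incoming hydride and the C8 hydrogen lies on the flank the hydride passes, which gives the threo alcohol. A chelate between the carbonyl oxygen and the aryloxy oxygen would give erythro instead. The reduction therefore needs a bulky hydride, a counter-ion that cannot chelate, and a silyl group on O9 that takes this oxygen out of play as a donor.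

The O9–Si bond of 9 is cut to give hydroxy ketone 8, (R)-2-(4-allyl-2,6-dimethoxyphenoxy)-3-hydroxy-1-(3,4,5-trimethoxyphenyl)propan-1-one. The silyl group is more than a spectator for the reduction: it caps a free beta-hydroxy ketone whose C8–H lies between a carbonyl and an aryloxy group and which could otherwise lose formaldehyde or water.

In 8 the C8–C9 bond is cut, which gives formaldehyde 7 and the Z trimethylsilyl enol ether 6. This cut simplifies most: it removes the last stereocentre, leaves a one-carbon electrophile of no cost, and leaves an achiral precursor. Cutting C7–C8 instead would call for a chiral aryloxyacetyl enolate with a stoichiometric auxiliary. Cutting C8–O4' would put a hindered phenol into a substitution at a secondary carbon. Cutting the ring A–C7 bond would pass through an aldehyde with a labile alpha-centre. In the forward direction the enol ether has to add to formaldehyde in water under a chiral Lewis acid that selects one face of C8, and the medium has to stay near neutral so that 8 keeps its configuration.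

Enol ether 6 comes from ketone 4, 2-(4-allyl-2,6-dimethoxyphenoxy)-1-(3,4,5-trimethoxyphenyl)ethan-1-one, by way of its lithium enolate 5 (O–Si bond). Only one alpha-carbon can be deprotonated, so there is no regiochemical question. The geometry should be Z because lithium is held between the enolate oxygen and the aryloxy oxygen and because ring A avoids the substituent on C8. A single enol ether geometry is what the catalyst of the key step needs.

Ketone 4 is cut at the C8–O4' bond into bromide 2, 2-bromo-1-(3,4,5-trimethoxyphenyl)ethan-1-one, and phenol 3, 4-allyl-2,6-dimethoxyphenol. At this stage C8 is a primary carbon activated by the carbonyl, so even the doubly ortho-substituted phenoxide of 3 should substitute quickly, and nothing stereochemical is at stake. Ring B arrives complete with its allyl group.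

Bromide 2 comes from 3',4',5'-trimethoxyacetophenone 1 by cutting the C8–Br bond. The forward bromination must go to the methyl group and not to the electron-rich ring A.

## Alternatives that were turned down

Alternative 1: Auxiliary-controlled glycolate aldol across C7–C8.
- **Disconnection:** C7–C8, between an aryloxyacetyl enolate and an aromatic aldehyde.
- **Forward key step:** the acyl oxazolidinone A1, (S)-4-benzyl-3-[2-(4-allyl-2,6-dimethoxyphenoxy)acetyl]oxazolidin-2-one, is converted into its dibutylboron Z enolate. This adds to 3,4,5-trimethoxybenzaldehyde A2 through a closed chair transition state and should give the syn aldol A3 with the 2S,3R configuration. Reductive removal of the auxiliary would lead straight to diol 11.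
- **For it:** one step makes the C7–C8 bond and both stereocentres. The syn relationship of a glycolate boron aldol is exactly the threo relationship of the target. No configurationally labile ketone is ever present. From phenol 3 the target would be reached in about five steps, fewer than here. On step count and on certainty of the relative configuration this alternative is the stronger plan.
- **Against it:** chirality and boron are used in stoichiometric amount. The auxiliary must be attached and then removed by hydride next to a crowded alpha-aryloxy carbon, where attack on the ring carbonyl of the oxazolidinone competes. C7 and C8 are locked together, so a mixed outcome cannot be corrected at one centre alone.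
- **Comparison:** the chosen strategy offers in its place asymmetric induction from a tenth of an equivalent of ligand on an achiral precursor made in three simple steps, and a C7 centre that is set separately and can be steered to either diastereomer or inverted.

Alternative 2: Biomimetic radical cross-coupling and hydration.
- **Disconnection:** C8–O4' and C7–O, in the manner of lignin biosynthesis.
- **Forward key step:** one-electron oxidation of sinapyl alcohol A4 and phenol 3 (a silver oxidant, a peroxidase with peroxide, or an anode) is meant to join C8 of the radical of A4 to O4' of the phenoxyl radical of 3. This gives the quinone methide A5, to whose C7 water then adds. The product would be the threo triol A6, which carries a free phenol on ring A.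
- **For it:** it is by far the shortest way to the skeleton, needs no protecting group up to that point, and uses the biogenetic building blocks. In step economy it is stronger than the chosen route.
- **Against it:** nothing in the coupling is chiral, so A6 can only be racemic and the single enantiomer would need a resolution. The radical of A4 carries much of its spin density at C8 and can couple with itself, so cross-coupling is statistical at best. Water adds to the planar C7 of A5 from either face, and with two methoxy groups on ring A the erythro mode is expected to be favoured. The ring A phenol would still have to be methylated in the presence of two alcohols.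
- **Comparison:** the chosen strategy gives up brevity for control of both absolute and relative configuration by design.

Alternative 3: Chelation-controlled aryl addition to an alpha-aryloxy aldehyde.
- **Disconnection:** ring A–C7, an aryl nucleophile on an alpha-aryloxy aldehyde.
- **Forward key step:** (3,4,5-trimethoxyphenyl)magnesium bromide A9 adds to the (R)-aldehyde A8, (R)-2-(4-allyl-2,6-dimethoxyphenoxy)-3-[(tert-butyldimethylsilyl)oxy]propanal, with a magnesium Lewis acid present. A chelate between the aldehyde oxygen and the aryloxy oxygen should direct the aryl group so that A10 forms, which is the same compound as 10 of the chosen route. A8 would come from the chiral-pool hydroxy ester A7, methyl (S)-3-[(tert-butyldimethylsilyl)oxy]-2-hydroxypropanoate, by etherification with phenol 3 under inversion and partial reduction.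
- **For it:** C8 is bought with known absolute configuration, which is more certain than any catalytic induction. The route is convergent and meets the chosen route at 10, so the end game is the same and the length is about equal.
- **Against it:** the C8–O4' bond has to be made at a secondary carbon with a phenol hindered on both sides. A8 has an acidic hydrogen on C8 next to the aldehyde and can lose its configuration before or during the addition. The threo outcome depends on a chelate through a weakly basic aryl ether oxygen, while the non-chelated Felkin–Anh path gives the erythro isomer, so the selectivity rests on a balance.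
- **Comparison:** in the chosen strategy the ether bond is made at a primary carbon, and threo at C7 comes from the non-chelated mode of a hydride reduction. That only asks for chelation to be switched off, which a bulky reagent and a sequestered cation can do.

Key step: step 4

Assumption: by analogy with alpha-alkyl aryl ketone enol ethers, the (R,R)-ligand is taken to direct formaldehyde to the face of 6 that makes C8 R; the sense is checked on the first run, and if it is opposite the (S,S)-ligand is used with nothing else changed.

## Route

Step 1
Reactants: 1 3',4',5'-trimethoxyacetophenone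
Product: 2 2-bromo-1-(3,4,5-trimethoxyphenyl)ethan-1-one
Conditions: CuBr2 (2.1 equiv), EtOAc/CHCl3 (1:1), reflux
Reagents that add atoms: copper dibromide (CuBr2), Br[Cu]Br
Why: Alpha-bromination of an aryl methyl ketone with CuBr2 goes through the copper-bound enol and delivers bromine to the methyl carbon; unlike free Br2 it should leave the electron-rich ring A unbrominated and stop at the monobromide.

Step 2
Reactants: 2 2-bromo-1-(3,4,5-trimethoxyphenyl)ethan-1-one; 3 4-allyl-2,6-dimethoxyphenol
Product: 4 2-(4-allyl-2,6-dimethoxyphenoxy)-1-(3,4,5-trimethoxyphenyl)ethan-1-one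
Conditions: K2CO3 (1.5 equiv), acetone, rt to 50 °C
Reagents that add atoms: none
Why: Williamson ether synthesis; the phenacyl bromide is an SN2 electrophile activated by the adjacent carbonyl, so even the phenoxide of 3 with its two ortho-methoxy groups should substitute cleanly at this primary carbon, and the carbonate base is too weak to move the allyl double bond.

Step 3
Reactants: 4 2-(4-allyl-2,6-dimethoxyphenoxy)-1-(3,4,5-trimethoxyphenyl)ethan-1-one
Product: 6 (Z)-[2-(4-allyl-2,6-dimethoxyphenoxy)-1-(3,4,5-trimethoxyphenyl)ethenyloxy]trimethylsilane, via lithium Z enolate 5 (not isolated)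
Conditions: LiN(SiMe3)2 (1.1 equiv), THF, −78 °C; Me3SiCl (1.3 equiv), −78 to 0 °C; pentane, filtration, no aqueous work-up
Reagents that add atoms: chlorotrimethylsilane, C[Si](C)(C)Cl
Why: Kinetic deprotonation at C8, the only enolisable position, followed by O-silylation of the enolate (silyl enol ether formation); lithium bridged between the enolate oxygen and the aryloxy oxygen, together with allylic strain between ring A and the C8 substituent, should place the silyloxy and aryloxy groups cis, that is Z.

Step 4
Reactants: 6 (Z)-[2-(4-allyl-2,6-dimethoxyphenoxy)-1-(3,4,5-trimethoxyphenyl)ethenyloxy]trimethylsilane; 7 formaldehyde (35% aqueous solution, 5 equiv)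
Product: 8 (R)-2-(4-allyl-2,6-dimethoxyphenoxy)-3-hydroxy-1-(3,4,5-trimethoxyphenyl)propan-1-one
Conditions: Sc(OTf)3 (10 mol%), (R,R)-6,6'-bis(1-hydroxy-2,2-dimethylpropyl)-2,2'-bipyridine (12 mol%), DME/H2O (9:1), −20 °C
Reagents that add atoms: none
Why: This is a catalytic asymmetric Mukaiyama aldol reaction (hydroxymethylation) in aqueous medium: Sc(OTf)3 and the tetradentate bipyridine diol form a water-stable chiral complex of trivalent scandium that binds formaldehyde at an open coordination site. Carbon C8 of enol ether 6 attacks the bound formaldehyde through an open transition state and makes the C8–C9 bond, after which water takes the silicon off the oxocarbenium ion so that the C7 ketone returns and the catalyst turns over. The closest known reaction type is the hydroxymethylation of trimethylsilyl enol ethers of alpha-substituted aryl ketones with aqueous formaldehyde under this same catalyst; here the alpha-substituent is an aryloxy group in place of an alkyl group. No ring is closed. The one new stereocentre, C8, is set by the ligand, whose two tert-butyl carbinol arms block one side of the coordinated aldehyde so that only one enantioface of the enol ether can reach it; the configuration is R under the assumption stated before the steps. The step needs enantioface selection and needs C–C bond formation to outrun hydrolysis of 6; the single Z geometry of 6 secures the first, and the excess of formaldehyde, the low temperature and the mostly organic solvent favour the second. The medium stays near neutral, so the C8–H of 8, which lies between a ketone and an aryloxy group, should not be removed and neither epimerisation nor loss of formaldehyde is expected before the next step.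

Step 5
Reactants: 8 (R)-2-(4-allyl-2,6-dimethoxyphenoxy)-3-hydroxy-1-(3,4,5-trimethoxyphenyl)propan-1-one
Product: 9 (R)-2-(4-allyl-2,6-dimethoxyphenoxy)-3-[(tert-butyldimethylsilyl)oxy]-1-(3,4,5-trimethoxyphenyl)propan-1-one
Conditions: TBSCl (1.2 equiv), imidazole (2 equiv), CH2Cl2, 0 °C
Reagents that add atoms: tert-butyldimethylsilyl chloride, CC(C)(C)[Si](C)(C)Cl
Why: Silylation of a primary alcohol with imidazole as nucleophilic catalyst and acid scavenger; the base is too weak to enolise the ketone at 0 °C, so C8 should keep its configuration, and with O9 capped the retro-aldol path is closed and O9 no longer acts as a donor toward a metal.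

Step 6
Reactants: 9 (R)-2-(4-allyl-2,6-dimethoxyphenoxy)-3-[(tert-butyldimethylsilyl)oxy]-1-(3,4,5-trimethoxyphenyl)propan-1-one
Product: 10 (1R,2R)-2-(4-allyl-2,6-dimethoxyphenoxy)-3-[(tert-butyldimethylsilyl)oxy]-1-(3,4,5-trimethoxyphenyl)propan-1-ol
Conditions: KBH(s-Bu)3 (1.2 equiv), 18-crown-6 (1.2 equiv), THF, −78 °C; then aq. NaOH, H2O2, 0 °C
Reagents that add atoms: none
Why: Diastereoselective ketone reduction by a bulky trialkylborohydride under Felkin–Anh control: with potassium held in the crown ether no chelate should form, the C8–O bond to ring B lies anti to the incoming hydride, the C8 hydrogen flanks its path and the silyloxymethyl group sits inside, so hydride should reach the face of the C7 carbonyl that gives the 7R (threo) alcohol. The oxidative work-up only destroys the borane and does not touch the isolated allyl double bond.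

Step 7
Reactants: 10 (1R,2R)-2-(4-allyl-2,6-dimethoxyphenoxy)-3-[(tert-butyldimethylsilyl)oxy]-1-(3,4,5-trimethoxyphenyl)propan-1-ol
Product: 11 (1R,2R)-2-(4-allyl-2,6-dimethoxyphenoxy)-1-(3,4,5-trimethoxyphenyl)propane-1,3-diol
Conditions: Bu4NF (1.2 equiv), THF, 0 °C
Reagents that add atoms: none
Why: Fluoride cleavage of a primary silyl ether, driven by the strength of the Si–F bond; nothing in 10 is base-sensitive any longer, and avoiding acid keeps the C7 carbinol from ionising.

Step 8
Reactants: 11 (1R,2R)-2-(4-allyl-2,6-dimethoxyphenoxy)-1-(3,4,5-trimethoxyphenyl)propane-1,3-diol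
Product: 12 (2R,3R)-2-(4-allyl-2,6-dimethoxyphenoxy)-3-hydroxy-3-(3,4,5-trimethoxyphenyl)propyl acetate
Conditions: AcCl (1.05 equiv), 2,4,6-collidine (2 equiv), CH2Cl2, −78 °C
Reagents that add atoms: acetyl chloride, CC(=O)Cl
Why: Kinetically controlled acylation of a diol with an acyl chloride and a hindered pyridine base at low temperature selects the primary hydroxyl; O7 is secondary, benzylic and shielded by ring A and by the aryloxy group on C8, so the monoacetate at O9 should form, and the weak, non-nucleophilic base gives no opening for acyl migration.

## Compound list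

1 | 3',4',5'-trimethoxyacetophenone | CC(=O)c1cc(OC)c(OC)c(OC)c1 | starting material
2 | 2-bromo-1-(3,4,5-trimethoxyphenyl)ethan-1-one | BrCC(=O)c1cc(OC)c(OC)c(OC)c1 | intermediate
3 | 4-allyl-2,6-dimethoxyphenol | C=CCc1cc(OC)c(O)c(OC)c1 | starting material
4 | 2-(4-allyl-2,6-dimethoxyphenoxy)-1-(3,4,5-trimethoxyphenyl)ethan-1-one | O=C(COc1c(OC)cc(CC=C)cc1OC)c1cc(OC)c(OC)c(OC)c1 | intermediate
5 | lithium (Z)-2-(4-allyl-2,6-dimethoxyphenoxy)-1-(3,4,5-trimethoxyphenyl)ethen-1-olate | [Li+].[O-]/C(c1cc(OC)c(OC)c(OC)c1)=C\Oc1c(OC)cc(CC=C)cc1OC | intermediate
6 | (Z)-[2-(4-allyl-2,6-dimethoxyphenoxy)-1-(3,4,5-trimethoxyphenyl)ethenyloxy]trimethylsilane | C[Si](C)(C)O/C(c1cc(OC)c(OC)c(OC)c1)=C\Oc1c(OC)cc(CC=C)cc1OC | intermediate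
7 | formaldehyde | C=O | starting material
8 | (R)-2-(4-allyl-2,6-dimethoxyphenoxy)-3-hydroxy-1-(3,4,5-trimethoxyphenyl)propan-1-one | O=C(c1cc(OC)c(OC)c(OC)c1)[C@H](Oc1c(OC)cc(CC=C)cc1OC)CO | intermediate
9 | (R)-2-(4-allyl-2,6-dimethoxyphenoxy)-3-[(tert-butyldimethylsilyl)oxy]-1-(3,4,5-trimethoxyphenyl)propan-1-one | O=C(c1cc(OC)c(OC)c(OC)c1)[C@H](Oc1c(OC)cc(CC=C)cc1OC)CO[Si](C)(C)C(C)(C)C | intermediate
10 | (1R,2R)-2-(4-allyl-2,6-dimethoxyphenoxy)-3-[(tert-butyldimethylsilyl)oxy]-1-(3,4,5-trimethoxyphenyl)propan-1-ol | C=CCc1cc(OC)c(O[C@H](CO[Si](C)(C)C(C)(C)C)[C@H](O)c2cc(OC)c(OC)c(OC)c2)c(OC)c1 | intermediate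
11 | (1R,2R)-2-(4-allyl-2,6-dimethoxyphenoxy)-1-(3,4,5-trimethoxyphenyl)propane-1,3-diol | C=CCc1cc(OC)c(O[C@H](CO)[C@H](O)c2cc(OC)c(OC)c(OC)c2)c(OC)c1 | intermediate
12 | (2R,3R)-2-(4-allyl-2,6-dimethoxyphenoxy)-3-hydroxy-3-(3,4,5-trimethoxyphenyl)propyl acetate | C=CCc1cc(OC)c(O[C@H](COC(C)=O)[C@H](O)c2cc(OC)c(OC)c(OC)c2)c(OC)c1 | target

## Step count and least certain steps

Total step count: 8. Longest linear sequence: 8 steps (1 to 12).

**Step 4 (key step).** What is most likely to go wrong is erosion of enantioface selection: the aryloxy oxygen with its two flanking methoxy groups can bind the scandium centre in competition with formaldehyde and disturb the chiral pocket. Hydrolysis of the enol ether back to ketone 4 may also outrun C–C bond formation. The fallback sets out from phenol 3 and comes back to the route at silyl ether 9, with a stoichiometric auxiliary in place of the catalyst. Phenol 3 is alkylated with bromoacetic acid (NaH, 2.2 equiv, THF) to (4-allyl-2,6-dimethoxyphenoxy)acetic acid F1. Its mixed pivalic anhydride acylates the lithium salt of (S)-4-benzyloxazolidin-2-one to give (S)-4-benzyl-3-[2-(4-allyl-2,6-dimethoxyphenoxy)acetyl]oxazolidin-2-one F2, which is the same compound as A1. The chelated titanium Z enolate of F2 (TiCl4, i-Pr2NEt, CH2Cl2, 0 °C) is hydroxymethylated with 1,3,5-trioxane and further TiCl4 on the face away from the benzyl group. This should give (S)-4-benzyl-3-[(R)-2-(4-allyl-2,6-dimethoxyphenoxy)-3-hydroxypropanoyl]oxazolidin-2-one F3. Transamination (MeNHOMe·HCl, AlMe3), helped by the free hydroxyl, gives the Weinreb amide (R)-2-(4-allyl-2,6-dimethoxyphenoxy)-3-hydroxy-N-methoxy-N-methylpropanamide F4. Silylation (TBSCl, imidazole) gives (R)-2-(4-allyl-2,6-dimethoxyphenoxy)-3-[(tert-butyldimethylsilyl)oxy]-N-methoxy-N-methylpropanamide F5. Commercial (3,4,5-trimethoxyphenyl)magnesium bromide (THF, 0 °C) then converts F5 into ketone 9.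

**Step 6.** The likely failure is a turn of the facial preference toward the erythro alcohol, because the carbonyl oxygen and the aryloxy oxygen with its ortho-methoxy groups form a pocket that can still hold a cation. Enolisation toward C8 by the basic hydride, with loss of configuration there, is the second risk. The fallback sets out from ketone 9 and comes back at alcohol 10; it uses the chelate on purpose and then inverts C7. Zn(BH4)2 in Et2O at −20 °C should reduce 9 through the zinc chelate to (1S,2R)-2-(4-allyl-2,6-dimethoxyphenoxy)-3-[(tert-butyldimethylsilyl)oxy]-1-(3,4,5-trimethoxyphenyl)propan-1-ol F6. A Mitsunobu reaction (4-nitrobenzoic acid, PPh3, diisopropyl azodicarboxylate, THF) inverts C7 and gives (1R,2R)-2-(4-allyl-2,6-dimethoxyphenoxy)-3-[(tert-butyldimethylsilyl)oxy]-1-(3,4,5-trimethoxyphenyl)propyl 4-nitrobenzoate F7. Methanolysis (K2CO3, MeOH, 0 °C) releases alcohol 10.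

**Step 8.** The risk is incomplete discrimination between O9 and O7, giving over-acylation or some acetate on the wrong oxygen, and acyl migration during isolation. The fallback sets out from alcohol 10 and comes back at target 12; it replaces kinetic discrimination by differential protection. Silylation of O7 (t-BuMe2SiOTf, 2,6-lutidine, CH2Cl2, −78 °C) gives (1R,2R)-2-(4-allyl-2,6-dimethoxyphenoxy)-1,3-bis[(tert-butyldimethylsilyl)oxy]-1-(3,4,5-trimethoxyphenyl)propane F8. Buffered HF·pyridine (pyridine, THF, 0 °C) removes the less hindered primary silyl group first and gives (2R,3R)-2-(4-allyl-2,6-dimethoxyphenoxy)-3-[(tert-butyldimethylsilyl)oxy]-3-(3,4,5-trimethoxyphenyl)propan-1-ol F9. Acetylation (Ac2O, pyridine, 4-dimethylaminopyridine) gives (2R,3R)-2-(4-allyl-2,6-dimethoxyphenoxy)-3-[(tert-butyldimethylsilyl)oxy]-3-(3,4,5-trimethoxyphenyl)propyl acetate F10. Longer exposure to HF·pyridine (THF, rt) removes the secondary silyl group and leaves target 12.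

**Step 5.** The risk is loss of configuration at C8 through base-mediated enolisation, together with retro-aldol loss of formaldehyde or elimination of water from the free beta-hydroxy ketone while it waits for protection. The fallback sets out from hydroxy ketone 8 and comes back at diol 11; it protects under acid catalysis with an acetal instead of under base with a silyl chloride. 2-Methoxypropene with catalytic pyridinium 4-toluenesulfonate (CH2Cl2, 0 °C) gives (R)-2-(4-allyl-2,6-dimethoxyphenoxy)-3-[(2-methoxypropan-2-yl)oxy]-1-(3,4,5-trimethoxyphenyl)propan-1-one F11. The reduction of step 6 (KBH(s-Bu)3, 18-crown-6, THF, −78 °C) should give (1R,2R)-2-(4-allyl-2,6-dimethoxyphenoxy)-3-[(2-methoxypropan-2-yl)oxy]-1-(3,4,5-trimethoxyphenyl)propan-1-ol F12. Methanolysis of the acetal (pyridinium 4-toluenesulfonate, MeOH, 0 °C) gives diol 11.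

## Further compounds

F1 | step 4 | (4-allyl-2,6-dimethoxyphenoxy)acetic acid | OC(=O)COc1c(OC)cc(CC=C)cc1OC
F2 | step 4 | (S)-4-benzyl-3-[2-(4-allyl-2,6-dimethoxyphenoxy)acetyl]oxazolidin-2-one | O=C(COc1c(OC)cc(CC=C)cc1OC)N1[C@@H](Cc2ccccc2)COC1=O
F3 | step 4 | (S)-4-benzyl-3-[(R)-2-(4-allyl-2,6-dimethoxyphenoxy)-3-hydroxypropanoyl]oxazolidin-2-one | O=C([C@H](Oc1c(OC)cc(CC=C)cc1OC)CO)N1[C@@H](Cc2ccccc2)COC1=O
F4 | step 4 | (R)-2-(4-allyl-2,6-dimethoxyphenoxy)-3-hydroxy-N-methoxy-N-methylpropanamide | CON(C)C(=O)[C@H](Oc1c(OC)cc(CC=C)cc1OC)CO
F5 | step 4 | (R)-2-(4-allyl-2,6-dimethoxyphenoxy)-3-[(tert-butyldimethylsilyl)oxy]-N-methoxy-N-methylpropanamide | CON(C)C(=O)[C@H](Oc1c(OC)cc(CC=C)cc1OC)CO[Si](C)(C)C(C)(C)C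
F6 | step 6 | (1S,2R)-2-(4-allyl-2,6-dimethoxyphenoxy)-3-[(tert-butyldimethylsilyl)oxy]-1-(3,4,5-trimethoxyphenyl)propan-1-ol | C=CCc1cc(OC)c(O[C@H](CO[Si](C)(C)C(C)(C)C)[C@@H](O)c2cc(OC)c(OC)c(OC)c2)c(OC)c1
F7 | step 6 | (1R,2R)-2-(4-allyl-2,6-dimethoxyphenoxy)-3-[(tert-butyldimethylsilyl)oxy]-1-(3,4,5-trimethoxyphenyl)propyl 4-nitrobenzoate | C=CCc1cc(OC)c(O[C@H](CO[Si](C)(C)C(C)(C)C)[C@H](OC(=O)c3ccc(cc3)[N+](=O)[O-])c2cc(OC)c(OC)c(OC)c2)c(OC)c1
F8 | step 8 | (1R,2R)-2-(4-allyl-2,6-dimethoxyphenoxy)-1,3-bis[(tert-butyldimethylsilyl)oxy]-1-(3,4,5-trimethoxyphenyl)propane | C=CCc1cc(OC)c(O[C@H](CO[Si](C)(C)C(C)(C)C)[C@H](O[Si](C)(C)C(C)(C)C)c2cc(OC)c(OC)c(OC)c2)c(OC)c1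
F9 | step 8 | (2R,3R)-2-(4-allyl-2,6-dimethoxyphenoxy)-3-[(tert-butyldimethylsilyl)oxy]-3-(3,4,5-trimethoxyphenyl)propan-1-ol | C=CCc1cc(OC)c(O[C@H](CO)[C@H](O[Si](C)(C)C(C)(C)C)c2cc(OC)c(OC)c(OC)c2)c(OC)c1
F10 | step 8 | (2R,3R)-2-(4-allyl-2,6-dimethoxyphenoxy)-3-[(tert-butyldimethylsilyl)oxy]-3-(3,4,5-trimethoxyphenyl)propyl acetate | C=CCc1cc(OC)c(O[C@H](COC(C)=O)[C@H](O[Si](C)(C)C(C)(C)C)c2cc(OC)c(OC)c(OC)c2)c(OC)c1
F11 | step 5 | (R)-2-(4-allyl-2,6-dimethoxyphenoxy)-3-[(2-methoxypropan-2-yl)oxy]-1-(3,4,5-trimethoxyphenyl)propan-1-one | O=C(c1cc(OC)c(OC)c(OC)c1)[C@H](Oc1c(OC)cc(CC=C)cc1OC)COC(C)(C)OC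
F12 | step 5 | (1R,2R)-2-(4-allyl-2,6-dimethoxyphenoxy)-3-[(2-methoxypropan-2-yl)oxy]-1-(3,4,5-trimethoxyphenyl)propan-1-ol | C=CCc1cc(OC)c(O[C@H](COC(C)(C)OC)[C@H](O)c2cc(OC)c(OC)c(OC)c2)c(OC)c1
A1 | alternative 1 | (S)-4-benzyl-3-[2-(4-allyl-2,6-dimethoxyphenoxy)acetyl]oxazolidin-2-one | O=C(COc1c(OC)cc(CC=C)cc1OC)N1[C@@H](Cc2ccccc2)COC1=O
A2 | alternative 1 | 3,4,5-trimethoxybenzaldehyde | O=Cc1cc(OC)c(OC)c(OC)c1
A3 | alternative 1 | (S)-4-benzyl-3-[(2S,3R)-2-(4-allyl-2,6-dimethoxyphenoxy)-3-hydroxy-3-(3,4,5-trimethoxyphenyl)propanoyl]oxazolidin-2-one | O=C([C@@H](Oc1c(OC)cc(CC=C)cc1OC)[C@H](O)c1cc(OC)c(OC)c(OC)c1)N1[C@@H](Cc2ccccc2)COC1=O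
A4 | alternative 2 | sinapyl alcohol, (E)-4-(3-hydroxyprop-1-enyl)-2,6-dimethoxyphenol | OC/C=C/c1cc(OC)c(O)c(OC)c1
A5 | alternative 2 | 4-[2-(4-allyl-2,6-dimethoxyphenoxy)-3-hydroxypropylidene]-2,6-dimethoxycyclohexa-2,5-dien-1-one (racemic) | O=C1C(OC)=CC(=CC(CO)Oc2c(OC)cc(CC=C)cc2OC)C=C1OC
A6 | alternative 2 | threo-2-(4-allyl-2,6-dimethoxyphenoxy)-1-(4-hydroxy-3,5-dimethoxyphenyl)propane-1,3-diol (racemate, (1R,2R) enantiomer drawn) | C=CCc1cc(OC)c(O[C@H](CO)[C@H](O)c2cc(OC)c(O)c(OC)c2)c(OC)c1
A7 | alternative 3 | methyl (S)-3-[(tert-butyldimethylsilyl)oxy]-2-hydroxypropanoate | COC(=O)[C@@H](O)CO[Si](C)(C)C(C)(C)C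
A8 | alternative 3 | (R)-2-(4-allyl-2,6-dimethoxyphenoxy)-3-[(tert-butyldimethylsilyl)oxy]propanal | O=C[C@H](Oc1c(OC)cc(CC=C)cc1OC)CO[Si](C)(C)C(C)(C)C
A9 | alternative 3 | (3,4,5-trimethoxyphenyl)magnesium bromide | COc1cc([Mg]Br)cc(OC)c1OC
A10 | alternative 3 | (1R,2R)-2-(4-allyl-2,6-dimethoxyphenoxy)-3-[(tert-butyldimethylsilyl)oxy]-1-(3,4,5-trimethoxyphenyl)propan-1-ol | CC(C)(C)[Si](C)(C)OC[C@@H](Oc1c(OC)cc(CC=C)cc1OC)[C@H](O)c1cc(OC)c(OC)c(OC)c1
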